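**Plan**
- Cuts: the C3–O acyl bond (ester, made last); C5–C1' (sp2–sp3 coupling on a C5 enol triflate); C8–C8a (ring expansion); C4a–C5 and C6–C8a (ketene [2+2]); N1–C8a and C3–C4 (enecarbamate from D-alanine).
- Forward order: the piperidine ring comes first, as its C4a=C8a enecarbamate. A cyclobutanone C4a–C5–C6–C8a is fused to it and then grown to the carbocycle C4a–C5–C6–C7–C8–C8a. The side chain follows and the octenoate comes last.
- Enabling feature: N1 sits on C8a and C5 can be carried as C=O, so donor and acceptor stand 1,3 across the four-membered ring. The C6–C8a bond ionises to an N-acyliminium ion (C8a) and a dienolate (O–C5=C6–C7=C8, using a vinyl group on C6), which recloses through C8.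
- Vinylketene delivers all four missing ring carbons C5–C8. The helper carbonyl at C5 then fixes the enol triflate position and leaves in the coupling; Cbz and benzyl leave in the hydrogenation.
- Stereochemistry: C2 from D-alanine; C3 by Felkin–Anh reduction; C4a and C8a by ketene addition anti to the pseudoaxial C2 methyl group, with C8a re-formed under control of C4a; C5 by convex-face hydrogenation; C5' from (R)-2-propyloxirane.

Key step: step 9

Remark: the locants N1, C2–C8a and C1'–C8' of the decahydroquinoline target are used for all intermediates. The target is read as (2R,3R,4aS,5S,8aR,5'R), that is 2,3-cis, with H4a, H5 and H8a all on the face of the C2 methyl group.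

**Route**

Step 1
Reactants: 1 (R)-2-propyloxirane; 2 allylmagnesium chloride
Product: 3 (R)-oct-1-en-5-ol
Conditions: CuI (10 mol %), THF, −30 to 0 °C; aq NH4Cl
Reagents that add atoms: none
Why: Copper-catalysed Grignard opening of a terminal epoxide is an SN2 attack at the CH2 terminus, so the C–O stereocentre (future C5', R) is carried over unchanged.

Step 2
Reactants: 3 (R)-oct-1-en-5-ol
Product: 4 tert-butyl(dimethyl)[(5R)-oct-1-en-5-yloxy]silane
Conditions: TBSCl, imidazole, DMF, rt
Reagents that add atoms: tert-butyldimethylsilyl chloride, CC(C)(C)[Si](C)(C)Cl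
Why: Standard silyl ether formation gives a group that survives hydroboration, cross-coupling, hydrogenation in EtOAc and carbodiimide esterification and falls to acid at the end.

Step 3
Reactants: 5 N-(benzyloxycarbonyl)-D-alanine
Product: 6 benzyl {(2R)-1-[methoxy(methyl)amino]-1-oxopropan-2-yl}carbamate
Conditions: CDI, CH2Cl2, 0 °C; then MeNH(OMe)·HCl, rt
Reagents that add atoms: N,O-dimethylhydroxylamine hydrochloride, CNOC.Cl
Why: Acyl imidazolide activation and aminolysis (Weinreb amide formation) proceeds without loss of configuration at the urethane-protected α-carbon, the future C2.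

Step 4
Reactants: 6 benzyl {(2R)-1-[methoxy(methyl)amino]-1-oxopropan-2-yl}carbamate; 7 [2-(1,3-dioxolan-2-yl)ethyl]magnesium bromide
Product: 8 benzyl [(2R)-5-(1,3-dioxolan-2-yl)-3-oxopentan-2-yl]carbamate
Conditions: 7 (2.5 equiv), THF, −20 to 0 °C; aq NH4Cl
Reagents that add atoms: none
Why: Weinreb ketone synthesis, in which the first equivalent removes N–H and the chelated tetrahedral adduct stops at the ketone, joins C3 to C4 with C4a and the masked C8a already in place.

Step 5
Reactants: 8 benzyl [(2R)-5-(1,3-dioxolan-2-yl)-3-oxopentan-2-yl]carbamate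
Product: 9 benzyl [(2R,3R)-5-(1,3-dioxolan-2-yl)-3-hydroxypentan-2-yl]carbamate
Conditions: LiBH(s-Bu)3, THF, −78 °C; aq NH4Cl
Reagents that add atoms: none
Why: Felkin–Anh-controlled reduction of a carbamate-protected α-amino ketone by a bulky, poorly chelating trialkylborohydride brings hydride in anti to the perpendicular nitrogen substituent and past H rather than CH3, which sets C3 as R (syn amino alcohol, the later 2,3-cis pair).

Step 6
Reactants: 9 benzyl [(2R,3R)-5-(1,3-dioxolan-2-yl)-3-hydroxypentan-2-yl]carbamate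
Product: 10 benzyl [(2R,3R)-3-(benzyloxy)-5-(1,3-dioxolan-2-yl)pentan-2-yl]carbamate
Conditions: 2-benzyloxy-1-methylpyridinium triflate, MgO, PhCF3, 83 °C
Reagents that add atoms: 2-benzyloxy-1-methylpyridinium triflate, C[n+]1ccccc1OCc1ccccc1.[O-]S(=O)(=O)C(F)(F)F
Why: Benzyl transfer from the pyridinium salt under neutral conditions avoids both an alkoxide, which would close on the Cbz group to an oxazolidinone, and an acid, which would open the acetal onto the free hydroxyl group.

Step 7
Reactants: 10 benzyl [(2R,3R)-3-(benzyloxy)-5-(1,3-dioxolan-2-yl)pentan-2-yl]carbamate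
Product: 12 benzyl (2R,3R)-3-(benzyloxy)-2-methyl-3,4-dihydropyridine-1(2H)-carboxylate, via hemiaminal 11 (not isolated)
Conditions: aq HCl (1 M, cat.), THF, 40 °C; then p-TsOH·H2O (5 mol %), toluene, reflux, Dean–Stark
Reagents that add atoms: none
Why: Acetal hydrolysis, closure of the carbamate N–H on the aldehyde (N1–C8a) and acid-catalysed dehydration of the hemiaminal is the standard entry to cyclic enecarbamates and touches no stereocentre.

Step 8
Reactants: 12 benzyl (2R,3R)-3-(benzyloxy)-2-methyl-3,4-dihydropyridine-1(2H)-carboxylate; 13 (E)-but-2-enoyl chloride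
Product: 15 benzyl (1S,3R,4R,6R,8S)-4-(benzyloxy)-8-ethenyl-3-methyl-7-oxo-2-azabicyclo[4.2.0]octane-2-carboxylate, via vinylketene 14 (not isolated)
Conditions: Et3N, cyclohexane, reflux, slow addition of 13
Reagents that add atoms: none
Why: In this thermal ketene–alkene [2+2] cycloaddition, known for cyclic enecarbamates and for vinylketene made by 1,4-dehydrochlorination of crotonyl chloride, the nucleophilic C4a bonds to the ketene carbonyl carbon (C5) and C8a to the ketene α-carbon (C6), addition is suprafacial on the alkene (cis fusion) and comes from the face opposite to the C2 methyl group, which A(1,3) strain with the carbamate holds pseudoaxial, and the vinyl group should end up endo at C6, a centre that step 9 erases.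

Step 9
Reactants: 15 benzyl (1S,3R,4R,6R,8S)-4-(benzyloxy)-8-ethenyl-3-methyl-7-oxo-2-azabicyclo[4.2.0]octane-2-carboxylate
Product: 17 benzyl (2R,3R,4aR,8aR)-3-(benzyloxy)-2-methyl-5-oxo-3,4,4a,5,8,8a-hexahydroquinoline-1(2H)-carboxylate, via iminium dienolate 16 (not isolated)
Conditions: Sc(OTf)3 (10 mol %), CH2Cl2, 0 °C to rt
Reagents that add atoms: none
Why: Proposed new method: Sc(OTf)3 binds the C5 carbonyl of 15, whose carbamate nitrogen on C8a (donor) and C5=O (acceptor) stand 1,3 across the four-membered ring, so that the strained C6–C8a bond ionises (retro-Mannich) to the N-acyliminium dienolate 16, which recloses through its γ-carbon C8 on C8a (vinylogous Mannich), a net 1,3-shift of C8a from C6 to C8 that turns ring C4a–C5–C6–C8a into ring C4a–C5–C6–C7–C8–C8a and releases the cyclobutanone strain. The closest known reaction types are the Lewis acid opening of cyclobutanones that carry a donor at C3 to 1,4-zwitterions (trapped in formal [4+2] annulations), the two-carbon ring expansion of 2-vinylcyclobutanones and 2-vinylcyclobutanols by 1,3-shift, and vinylogous Mannich closures on N-acyliminium ions; what is new is their union on a carbamate-donor 2-vinylcyclobutanone. The one ring that closes does so in the 6-(enolendo)-exo-trig mode. C8a is the only stereocentre made: the dienolate arm hangs from C4a on the face opposite to the C2 methyl group and lies parallel to the empty orbital left at C8a, so C8 can bond only on that face, which gives the cis ring fusion and is also the face that the pseudoaxial C2 methyl group leaves open (matched), while C2, C3 and C4a are not touched and the C6 centre disappears. The step needs cleavage of C6–C8a and not of C4a–C8a, secured by the vinyl group, which lets only the first cleavage deliver a conjugated dienolate (the second would give a strained eight-membered zwitterion), and it needs γ- over α-closure, secured because α-closure merely regenerates strained 15 reversibly whereas γ-closure gives the conjugated enone irreversibly. Loss of the C4a proton from 16 is the competing path and is held back because this C–H bond lies near the nodal plane of the iminium ion as long as the C4a–C5 bond is aligned with it, and because no base is present.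

Step 10
Reactants: 17 benzyl (2R,3R,4aR,8aR)-3-(benzyloxy)-2-methyl-5-oxo-3,4,4a,5,8,8a-hexahydroquinoline-1(2H)-carboxylate
Product: 19 benzyl (2R,3R,4aR,8aR)-3-(benzyloxy)-2-methyl-5-[(trifluoromethylsulfonyl)oxy]-3,4,4a,7,8,8a-hexahydroquinoline-1(2H)-carboxylate, via lithium enolate 18 (not isolated)
Conditions: LiBH(s-Bu)3, THF, −78 °C; then PhNTf2, −78 to 0 °C; aq NH4Cl
Reagents that add atoms: N-phenylbis(trifluoromethanesulfonimide), O=S(=O)(C(F)(F)F)N(c1ccccc1)S(=O)(=O)C(F)(F)F
Why: Conjugate (1,4) hydride addition of a trialkylborohydride to a β-unsubstituted cyclohexenone followed by O-triflation of the enolate gives the C5=C6 enol triflate regiospecifically, and at −78 °C the enolate does not equilibrate towards C4a, so the ring fusion is neither epimerised nor opened by β-elimination of the carbamate.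

Step 11
Reactants: 19 benzyl (2R,3R,4aR,8aR)-3-(benzyloxy)-2-methyl-5-[(trifluoromethylsulfonyl)oxy]-3,4,4a,7,8,8a-hexahydroquinoline-1(2H)-carboxylate; 4 tert-butyl(dimethyl)[(5R)-oct-1-en-5-yloxy]silane
Product: 21 benzyl (2R,3R,4aS,8aR)-3-(benzyloxy)-5-[(5R)-5-{[tert-butyl(dimethyl)silyl]oxy}octyl]-2-methyl-3,4,4a,7,8,8a-hexahydroquinoline-1(2H)-carboxylate, via B-alkyl-9-BBN 20 (not isolated)
Conditions: 4, 9-BBN-H, THF, 0 °C to rt; then 19, Pd(dppf)Cl2 (5 mol %), aq K3PO4, DMF–THF, 50 °C
Reagents that add atoms: none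
Why: Anti-Markovnikov hydroboration and B-alkyl Suzuki–Miyaura coupling join C1' to C5 (sp3–sp2) without touching any stereocentre.

Step 12
Reactants: 21 benzyl (2R,3R,4aS,8aR)-3-(benzyloxy)-5-[(5R)-5-{[tert-butyl(dimethyl)silyl]oxy}octyl]-2-methyl-3,4,4a,7,8,8a-hexahydroquinoline-1(2H)-carboxylate
Product: 23 tert-butyl (2R,3R,4aS,5S,8aR)-5-[(5R)-5-{[tert-butyl(dimethyl)silyl]oxy}octyl]-3-hydroxy-2-methyloctahydroquinoline-1(2H)-carboxylate, via amino alcohol 22 (not isolated)
Conditions: H2 (4 atm), Pd(OH)2/C, Boc2O, EtOAc, rt to 40 °C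
Reagents that add atoms: di-tert-butyl dicarbonate, CC(C)(C)OC(=O)OC(=O)OC(C)(C)C
Why: Heterogeneous hydrogenation should add H2 to C5=C6 from the convex face (the face of H4a and H8a), because A(1,2) strain between C1' and C4 holds C4 pseudoaxial over the other face, which sets C5 as S (H4a, H5 and H8a all cis), while the same catalyst hydrogenolyses the benzyl ether and the Cbz group and Boc2O caps the freed amine (hydrogenolysis with in situ carbamate exchange).

Step 13
Reactants: 23 tert-butyl (2R,3R,4aS,5S,8aR)-5-[(5R)-5-{[tert-butyl(dimethyl)silyl]oxy}octyl]-3-hydroxy-2-methyloctahydroquinoline-1(2H)-carboxylate; 24 (E)-oct-2-enoic acid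
Product: 25 tert-butyl (2R,3R,4aS,5S,8aR)-5-[(5R)-5-{[tert-butyl(dimethyl)silyl]oxy}octyl]-2-methyl-3-{[(2E)-oct-2-enoyl]oxy}octahydroquinoline-1(2H)-carboxylate
Conditions: DCC, DMAP, CH2Cl2, 0 °C to rt
Reagents that add atoms: none
Why: Steglich esterification acylates the only free hydroxyl group (C3–OH), nitrogen and C5'–O being blocked, and keeps the E geometry of the enoate.

Step 14
Reactants: 25 tert-butyl (2R,3R,4aS,5S,8aR)-5-[(5R)-5-{[tert-butyl(dimethyl)silyl]oxy}octyl]-2-methyl-3-{[(2E)-oct-2-enoyl]oxy}octahydroquinoline-1(2H)-carboxylate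
Product: 26 (2R,3R,4aS,5S,8aR)-5-[(5R)-5-hydroxyoctyl]-2-methyldecahydroquinolin-3-yl (2E)-oct-2-enoate
Conditions: TFA–CH2Cl2–H2O (45:50:5), 0 °C to rt; aq NaHCO3
Reagents that add atoms: none
Why: Aqueous acid cleaves the tert-butyl carbamate and the secondary silyl ether in one operation while the enoate ester, the E-alkene and all stereocentres are inert to it, and the mild bicarbonate work-up frees the amine without O-to-N acyl shift.

**Compound list**
1 | (R)-2-propyloxirane | CCC[C@@H]1CO1 | starting material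
2 | allylmagnesium chloride | C=CC[Mg]Cl | starting material
3 | (R)-oct-1-en-5-ol | C=CCC[C@H](O)CCC | intermediate
4 | tert-butyl(dimethyl)[(5R)-oct-1-en-5-yloxy]silane | C=CCC[C@H](O[Si](C)(C)C(C)(C)C)CCC | intermediate
5 | N-(benzyloxycarbonyl)-D-alanine | C[C@@H](NC(=O)OCc1ccccc1)C(=O)O | starting material
6 | benzyl {(2R)-1-[methoxy(methyl)amino]-1-oxopropan-2-yl}carbamate | C[C@@H](NC(=O)OCc1ccccc1)C(=O)N(C)OC | intermediate
7 | [2-(1,3-dioxolan-2-yl)ethyl]magnesium bromide | Br[Mg]CCC1OCCO1 | starting material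
8 | benzyl [(2R)-5-(1,3-dioxolan-2-yl)-3-oxopentan-2-yl]carbamate | C[C@@H](NC(=O)OCc1ccccc1)C(=O)CCC1OCCO1 | intermediate
9 | benzyl [(2R,3R)-5-(1,3-dioxolan-2-yl)-3-hydroxypentan-2-yl]carbamate (syn) | C[C@@H](NC(=O)OCc1ccccc1)[C@H](O)CCC1OCCO1 | intermediate
10 | benzyl [(2R,3R)-3-(benzyloxy)-5-(1,3-dioxolan-2-yl)pentan-2-yl]carbamate | C[C@@H](NC(=O)OCc1ccccc1)[C@H](OCc1ccccc1)CCC1OCCO1 | intermediate
11 | benzyl (2R,3R)-3-(benzyloxy)-6-hydroxy-2-methylpiperidine-1-carboxylate (hemiaminal, both C6 epimers) | c2ccccc2CO[C@@H]1CCC(O)N(C(=O)OCc2ccccc2)[C@@H]1C | intermediate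
12 | benzyl (2R,3R)-3-(benzyloxy)-2-methyl-3,4-dihydropyridine-1(2H)-carboxylate (enecarbamate, C4a=C8a) | c2ccccc2CO[C@@H]1CC=CN(C(=O)OCc2ccccc2)[C@@H]1C | intermediate
13 | (E)-but-2-enoyl chloride | C/C=C/C(=O)Cl | starting material
14 | buta-1,3-dien-1-one (vinylketene) | C=CC=C=O | intermediate
15 | benzyl (1S,3R,4R,6R,8S)-4-(benzyloxy)-8-ethenyl-3-methyl-7-oxo-2-azabicyclo[4.2.0]octane-2-carboxylate (cis-fused, four-membered ring anti to C2-Me, vinyl endo) | c3ccccc3CO[C@@H]1C[C@H]2C(=O)[C@@H](C=C)[C@H]2N(C(=O)OCc3ccccc3)[C@@H]1C | intermediate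
16 | N-acyliminium dienolate zwitterion (C8a=N1 iminium, O–C5=C6–C7=C8 dienolate on C4a, scandium-bound at oxygen) | c3ccccc3CO[C@@H]1C[C@@H](C([O-])=CC=C)C=[N+](C(=O)OCc3ccccc3)[C@@H]1C | intermediate
17 | benzyl (2R,3R,4aR,8aR)-3-(benzyloxy)-2-methyl-5-oxo-3,4,4a,5,8,8a-hexahydroquinoline-1(2H)-carboxylate (cis-fused C6=C7 enone) | c3ccccc3CO[C@@H]1C[C@H]2C(=O)C=CC[C@H]2N(C(=O)OCc3ccccc3)[C@@H]1C | intermediate
18 | lithium C5=C6 enolate of the saturated C5 ketone | c3ccccc3CO[C@@H]1C[C@H]2C([O-])=CCC[C@H]2N(C(=O)OCc3ccccc3)[C@@H]1C.[Li+] | intermediate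
19 | benzyl (2R,3R,4aR,8aR)-3-(benzyloxy)-2-methyl-5-[(trifluoromethylsulfonyl)oxy]-3,4,4a,7,8,8a-hexahydroquinoline-1(2H)-carboxylate | c3ccccc3CO[C@@H]1C[C@H]2C(OS(=O)(=O)C(F)(F)F)=CCC[C@H]2N(C(=O)OCc3ccccc3)[C@@H]1C | intermediate
20 | 9-[(5R)-5-{[tert-butyl(dimethyl)silyl]oxy}octyl]-9-borabicyclo[3.3.1]nonane | B1(CCCC[C@H](O[Si](C)(C)C(C)(C)C)CCC)C2CCCC1CCC2 | intermediate
21 | benzyl (2R,3R,4aS,8aR)-3-(benzyloxy)-5-[(5R)-5-{[tert-butyl(dimethyl)silyl]oxy}octyl]-2-methyl-3,4,4a,7,8,8a-hexahydroquinoline-1(2H)-carboxylate | c3ccccc3CO[C@@H]1C[C@H]2C(CCCC[C@H](O[Si](C)(C)C(C)(C)C)CCC)=CCC[C@H]2N(C(=O)OCc3ccccc3)[C@@H]1C | intermediate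
22 | (2R,3R,4aS,5S,8aR)-5-[(5R)-5-{[tert-butyl(dimethyl)silyl]oxy}octyl]-2-methyldecahydroquinolin-3-ol | O[C@@H]1C[C@H]2[C@@H](CCCC[C@H](O[Si](C)(C)C(C)(C)C)CCC)CCC[C@H]2N[C@@H]1C | intermediate
23 | tert-butyl (2R,3R,4aS,5S,8aR)-5-[(5R)-5-{[tert-butyl(dimethyl)silyl]oxy}octyl]-3-hydroxy-2-methyloctahydroquinoline-1(2H)-carboxylate | O[C@@H]1C[C@H]2[C@@H](CCCC[C@H](O[Si](C)(C)C(C)(C)C)CCC)CCC[C@H]2N(C(=O)OC(C)(C)C)[C@@H]1C | intermediate
24 | (E)-oct-2-enoic acid | CCCCC/C=C/C(=O)O | starting material
25 | tert-butyl (2R,3R,4aS,5S,8aR)-5-[(5R)-5-{[tert-butyl(dimethyl)silyl]oxy}octyl]-2-methyl-3-{[(2E)-oct-2-enoyl]oxy}octahydroquinoline-1(2H)-carboxylate | CCCCC/C=C/C(=O)O[C@@H]1C[C@H]2[C@@H](CCCC[C@H](O[Si](C)(C)C(C)(C)C)CCC)CCC[C@H]2N(C(=O)OC(C)(C)C)[C@@H]1C | intermediate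
26 | (2R,3R,4aS,5S,8aR)-5-[(5R)-5-hydroxyoctyl]-2-methyldecahydroquinolin-3-yl (2E)-oct-2-enoate | CCCCC/C=C/C(=O)O[C@@H]1C[C@H]2[C@@H](CCCC[C@H](O)CCC)CCC[C@H]2N[C@@H]1C | target

**Step count**
Total step count: 14. Longest linear sequence: 12 (steps 3 to 14, from 5).

**Steps most likely to fail**

Step 9. The iminium dienolate may lose its C4a proton, or fall apart to enecarbamate and ketene, faster than it closes through C8. The fallback uses known chemistry and breaks the other ring bond with light instead of a Lewis acid. It sets out from 15 and comes back at 19.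
- Direct irradiation of 15 (λ ≥ 300 nm, Pyrex, benzene, rt) should cleave the acyl–allyl bond between C5 and the vinyl-bearing carbon and re-bond the acyl carbon to the vinyl terminus. This is the photochemical 1,3-acyl shift of β,γ-unsaturated ketones. It again enlarges the four-membered ring by two carbons and touches neither C4a nor C8a, and gives the β,γ-enone F1. In this variant the vinyl-bearing carbon becomes C8.
- Hydrogenation of the isolated C7=C8 alkene with RhCl(PPh3)3 and H2 (benzene–EtOH), which spares both benzyl groups, gives the saturated ketone F2.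
- Kinetic deprotonation at C6 (LDA, THF, −78 °C) gives enolate 18, which PhNTf2 converts into 19.

Step 8. Oligomerisation of vinylketene may outrun its addition to the only moderately nucleophilic enecarbamate, or C4a may be acylated without ring closure. The fallback carries the vinyl group in masked form. It sets out from 12 and comes back at 15.
- 4-Chlorobutanoyl chloride and Et3N (cyclohexane, reflux) generate (2-chloroethyl)ketene F3, a plain alkylketene of the kind known to add to cyclic enecarbamates. It should give the chloroethyl cyclobutanone F4 with the same regiochemistry and facial sense.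
- Preformed PhSeNa (from PhSeSePh and NaBH4, EtOH, 0 °C) displaces chloride to give the selenide F5.
- H2O2 (THF, 0 °C to rt) gives the selenoxide F6, whose syn elimination unveils the vinyl group of 15.

Step 12. Facial selectivity may be poor, or the double bond may migrate into the ring fusion on the palladium surface with loss of the C4a configuration. The fallback separates alkene reduction from hydrogenolysis and makes it a radical process. It sets out from 21 and comes back at 23.
- Hydrogen-atom-transfer hydrogenation (Mn(dpm)3 cat., PhSiH3, t-BuOOH, i-PrOH, rt) puts a hydrogen atom on C6. The tertiary C5 radical then takes its hydrogen from the open convex face, without reversible metal hydride migration along the ring. This gives the saturated carbamate F7 with Cbz, benzyl and TBS intact.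
- H2, Pd(OH)2/C and Boc2O in EtOAc then give 23 by way of 22.

**Further compounds**
F1 | step 9 | benzyl (2R,3R,4aR,8aR)-3-(benzyloxy)-2-methyl-5-oxo-3,4,4a,5,6,8a-hexahydroquinoline-1(2H)-carboxylate | c3ccccc3CO[C@@H]1C[C@H]2C(=O)CC=C[C@H]2N(C(=O)OCc3ccccc3)[C@@H]1C
F2 | step 9 | benzyl (2R,3R,4aR,8aR)-3-(benzyloxy)-2-methyl-5-oxooctahydroquinoline-1(2H)-carboxylate | c3ccccc3CO[C@@H]1C[C@H]2C(=O)CCC[C@H]2N(C(=O)OCc3ccccc3)[C@@H]1C
F3 | step 8 | 4-chlorobut-1-en-1-one, (2-chloroethyl)ketene | O=C=CCCCl
F4 | step 8 | analogue of 15 with 2-chloroethyl in place of ethenyl | c3ccccc3CO[C@@H]1C[C@H]2C(=O)[C@@H](CCCl)[C@H]2N(C(=O)OCc3ccccc3)[C@@H]1C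
F5 | step 8 | analogue of 15 with 2-(phenylselanyl)ethyl in place of ethenyl | c3ccccc3CO[C@@H]1C[C@H]2C(=O)[C@@H](CC[Se]c4ccccc4)[C@H]2N(C(=O)OCc3ccccc3)[C@@H]1C
F6 | step 8 | selenoxide of F5 | c3ccccc3CO[C@@H]1C[C@H]2C(=O)[C@@H](CC[Se](=O)c4ccccc4)[C@H]2N(C(=O)OCc3ccccc3)[C@@H]1C
F7 | step 12 | benzyl (2R,3R,4aS,5S,8aR)-3-(benzyloxy)-5-[(5R)-5-{[tert-butyl(dimethyl)silyl]oxy}octyl]-2-methyloctahydroquinoline-1(2H)-carboxylate | c3ccccc3CO[C@@H]1C[C@H]2[C@@H](CCCC[C@H](O[Si](C)(C)C(C)(C)C)CCC)CCC[C@H]2N(C(=O)OCc3ccccc3)[C@@H]1C
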